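The heptane chain is traced back to a 1,6-diene and cut at C1=C2 and C6=C7. An enantiopure trans-4-hydroxycyclopent-2-enyl acetate supplies C2–C6 with the anti C3/C5 oxygens, and the ArCH= carbons of two 4-acetoxystyrenes become C1 and C7. One ruthenium-catalysed operation cleaves the five-membered ring's alkene (C2=C6) and caps both termini. The whole diarylheptanoid skeleton appears at once with both carbinol centres set. The feature exploited is the twofold symmetry of the C3–C5 anti-diol core with its identical arms. O3 and O5 are homotopic, so the sense of ring opening and any acetyl shift are immaterial. The precursor comes from the commercial cis monoacetate by one Mitsunobu inversion.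

Key step: step 3

Remark: commercial 1 is taken as enantiopure (carbinol carbon R, acetate-bearing carbon S); all open-chain compounds carry the target numbering (C3 = OAc, C5 = OH).

Step 1
Reactants: 1 (1R,4S)-cis-4-acetoxycyclopent-2-en-1-ol; 2 chloroacetic acid
Product: 3 (1S,4S)-4-acetoxycyclopent-2-en-1-yl chloroacetate (trans diester)
Conditions: PPh3, DIAD, ClCH2CO2H, THF, 0 °C → rt
Reagents that add atoms: chloroacetic acid (2), OC(=O)CCl
Why: Mitsunobu esterification, in which the acidic chloroacetate displaces the phosphorus-activated oxygen by SN2 with inversion, so the R carbinol carbon of 1 becomes S and cis becomes trans while the S acetate-bearing carbon is not touched.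

Step 2
Reactants: 3 (1S,4S)-4-acetoxycyclopent-2-en-1-yl chloroacetate
Product: 5 (1S,4S)-4-hydroxycyclopent-2-en-1-yl acetate (trans), via isothiouronium ester 4 (not isolated)
Conditions: thiourea, NaHCO3, EtOH, 55 °C
Reagents that add atoms: none
Why: Chemoselective chloroacetate removal with thiourea (S-alkylation followed by cyclisation–release), a path open only to the α-chloro ester because its alkoxide is expelled by intramolecular N-acylation, so the plain acetate and both C–O stereocentres remain as they are.

Step 3
Reactants: 5 (1S,4S)-4-hydroxycyclopent-2-en-1-yl acetate; 6 4-acetoxystyrene (two molecules incorporated, used in excess)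
Product: 9 (1E,3S,5S,6E)-1,7-bis(4-acetoxyphenyl)-5-hydroxyhepta-1,6-dien-3-yl acetate, via C6-terminal diene 7 (not isolated), via C2-terminal diene 8 (not isolated)
Conditions: Hoveyda–Grubbs II (2 × 2.5 mol %), 1,4-benzoquinone (10 mol %), inhibitor-free 6 (8 equiv, serves as medium), minimal PhMe, 25 °C, Ar sparge; EtOCH=CH2 quench before dilution
Reagents that add atoms: 4-acetoxystyrene (6), C=Cc1ccc(OC(C)=O)cc1
Why: Ring-opening/double cross-metathesis by the metallacyclobutane mechanism: the 4-acetoxybenzylidene formed from precatalyst and 6 adds [2+2] to the C2=C6 ring alkene of 5, cycloreversion opens the ring, 6 intercepts the open-chain alkylidene, and any vinyl terminus left (7, 8) is capped by ordinary cross-metathesis with loss of ethylene. The closest known reactions are the double-capping ring-opening cross-metathesis of cyclopentene and other weakly strained cycloalkenes with excess acyclic alkene under phosphine-free ruthenium catalysts, and the ring-rearrangement metathesis of 3,5-diheteroatom-substituted cyclopentenes, which shows that such ring alkenes do open. No ring is closed and no stereocentre is created, since the C3–O and C5–O bonds are spectators and read S,S here only because a vinyl carbon outranks the C4 methylene. The step needs opening to outrun reclosure and both ends to be capped, so the small strain energy is backed by high concentration and ambient temperature (both favour the open form), by sweeping out ethylene, and by the low reactivity of the allylically branched β-substituted styrene termini towards the catalyst. The hydroxyl is left free on purpose, because each face of the trans ring carries one allylic substituent: the small OH, able to hydrogen-bond to a ruthenium chloride, keeps one face accessible and should bias the metal towards C6 and away from the chelating acetate carbonyl, while benzoquinone intercepts ruthenium hydrides that would isomerise the allylic alcohol and also restrains radical polymerisation of 6. The regiochemistry of opening does not matter because both ends receive the same cap, and the alkene geometry does not matter because step 4 saturates both alkenes, E,E being the expected thermodynamic outcome.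

Step 4
Reactants: 9 (1E,3S,5S,6E)-1,7-bis(4-acetoxyphenyl)-5-hydroxyhepta-1,6-dien-3-yl acetate
Product: 10 (3R,5R)-1,7-bis(4-acetoxyphenyl)-5-hydroxyheptan-3-yl acetate
Conditions: 2-NO2C6H4SO2NHNH2 (NBSH, excess, in portions), Et3N, CH2Cl2, rt
Reagents that add atoms: none
Why: Diimide reduction (concerted syn hydrogen transfer from HN=NH released by base-induced fragmentation of NBSH) adds only to the C=C bonds and cannot ionise or hydrogenolyse the allylic C3–OAc and C5–OH bonds, the mild aprotic medium keeps the aryl acetates on so that no p-hydroxystyryl carbinyl ester able to expel acetate is ever present, and the descriptors change to R,R without any change in space.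

Step 5
Reactants: 10 (3R,5R)-1,7-bis(4-acetoxyphenyl)-5-hydroxyheptan-3-yl acetate
Product: 11 (3R,5R)-5-hydroxy-1,7-bis(4-hydroxyphenyl)heptan-3-yl acetate (target)
Conditions: NH4OAc, MeOH–H2O (4:1), rt
Reagents that add atoms: none
Why: Chemoselective solvolysis of phenolic acetates promoted by ammonium acetate under near-neutral conditions, in which aryloxide is a far better leaving group than a secondary alkoxide so only the two aryl esters should cleave, and a 1,3-acetyl shift between O3 and O5 would regenerate the same molecule because the two oxygens are homotopic.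

Compound list
1 | (1R,4S)-cis-4-acetoxycyclopent-2-en-1-ol | CC(=O)O[C@@H]1C=C[C@H](O)C1 | starting material
2 | chloroacetic acid | OC(=O)CCl | starting material
3 | (1S,4S)-4-acetoxycyclopent-2-en-1-yl chloroacetate | CC(=O)O[C@@H]1C=C[C@@H](OC(=O)CCl)C1 | intermediate
4 | (1S,4S)-4-acetoxycyclopent-2-en-1-yl 2-(carbamimidoylsulfanyl)acetate | CC(=O)O[C@@H]1C=C[C@@H](OC(=O)CSC(N)=N)C1 | intermediate
5 | (1S,4S)-trans-4-hydroxycyclopent-2-en-1-yl acetate | CC(=O)O[C@@H]1C=C[C@@H](O)C1 | intermediate
6 | 4-acetoxystyrene | C=Cc1ccc(OC(C)=O)cc1 | starting material
7 | (1E,3S,5S)-1-(4-acetoxyphenyl)-5-hydroxyhepta-1,6-dien-3-yl acetate | CC(=O)O[C@H](/C=C/c1ccc(OC(C)=O)cc1)C[C@H](O)C=C | intermediate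
8 | (3S,5S,6E)-7-(4-acetoxyphenyl)-5-hydroxyhepta-1,6-dien-3-yl acetate | CC(=O)O[C@H](C=C)C[C@H](O)/C=C/c1ccc(OC(C)=O)cc1 | intermediate
9 | (1E,3S,5S,6E)-1,7-bis(4-acetoxyphenyl)-5-hydroxyhepta-1,6-dien-3-yl acetate | CC(=O)O[C@H](/C=C/c1ccc(OC(C)=O)cc1)C[C@H](O)/C=C/c1ccc(OC(C)=O)cc1 | intermediate
10 | (3R,5R)-1,7-bis(4-acetoxyphenyl)-5-hydroxyheptan-3-yl acetate | CC(=O)O[C@H](CCc1ccc(OC(C)=O)cc1)C[C@H](O)CCc1ccc(OC(C)=O)cc1 | intermediate
11 | (3R,5R)-5-hydroxy-1,7-bis(4-hydroxyphenyl)heptan-3-yl acetate | CC(=O)O[C@H](CCc1ccc(O)cc1)C[C@H](O)CCc1ccc(O)cc1 | target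

Total step count: 5. Longest linear sequence: 5 steps (1 → 3 → 5 → 9 → 10 → 11).

Steps most likely to fail

Step 3.
- What may go wrong: the weakly strained, doubly allylically substituted ring alkene may not compete with self-metathesis of the styrene. The singly capped chain may also fold back by ring-closing metathesis faster than its vinyl end is capped, so that material shuttles between ring and open form until the catalyst dies. Hydride-induced isomerisation of the allylic alcohol is a second drain.
- Fallback (from 5, back at 11): the same two alkenes are made by carbonyl olefination instead of metathesis.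
- Silylation (TBSCl, imidazole, DMF) should give (1S,4S)-4-(tert-butyldimethylsilyloxy)cyclopent-2-en-1-yl acetate F1.
- Ozonolysis (O3, CH2Cl2, −78 °C; Me2S) cleaves C2=C6 to the protected (2S,4S)-2-acetoxy-4-silyloxypentanedial F2, which is used crude.
- Double Wittig olefination with the ylide from [4-(tert-butyldimethylsilyloxy)benzyl]triphenylphosphonium bromide (NaHMDS, THF, −78 °C) should give the tris-silylated diene acetate F3. Its E/Z composition is of no consequence.
- NBSH/Et3N saturates it to the tris-silylated heptyl acetate F4.
- HF·pyridine in THF removes all three silyl groups to reach 11.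

Step 4.
- What may go wrong: hydrogen transfer to two conjugated, allylically branched alkenes may be sluggish. Diimide would then disproportionate faster than it reduces, and saturation would stay incomplete.
- Fallback (from 9, back at 10): stoichiometric diimide transfer is replaced by homogeneous catalytic hydrogenation (H2, RhCl(PPh3)3, benzene–EtOH, rt). This adds hydrogen by an insertion pathway and should not ionise the allylic acetate as palladium on carbon can. No new compound is made.

Step 5.
- What may go wrong: chemoselectivity may erode through slow solvolysis of the secondary acetate, possibly assisted by the neighbouring hydroxyl, alongside cleavage of the aryl esters.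
- Fallback (from 10, back at 11): selectivity is given up and the monoacetate is rebuilt.
- Exhaustive methanolysis (K2CO3, MeOH) should give (3R,5R)-1,7-bis(4-hydroxyphenyl)heptane-3,5-diol F5.
- Trimethyl orthoacetate with catalytic camphorsulfonic acid in CH2Cl2 closes the 1,3-diol to the cyclic orthoacetate (4R,6R)-2-methoxy-2-methyl-4,6-bis[2-(4-hydroxyphenyl)ethyl]-1,3-dioxane F6.
- Aqueous acetic acid opens F6 to the hydroxy acetate. Because O3 and O5 are homotopic, either mode of opening gives 11, and the phenols are not acylated.

Further compounds
F1 | step 3 | (1S,4S)-4-[(tert-butyldimethylsilyl)oxy]cyclopent-2-en-1-yl acetate | CC(=O)O[C@@H]1C=C[C@@H](O[Si](C)(C)C(C)(C)C)C1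
F2 | step 3 | (2S,4S)-4-[(tert-butyldimethylsilyl)oxy]-1,5-dioxopentan-2-yl acetate | CC(=O)O[C@H](C=O)C[C@H](O[Si](C)(C)C(C)(C)C)C=O
F3 | step 3 | (3S,5S)-5-[(tert-butyldimethylsilyl)oxy]-1,7-bis{4-[(tert-butyldimethylsilyl)oxy]phenyl}hepta-1,6-dien-3-yl acetate (E/Z mixture) | CC(=O)O[C@H](C=Cc1ccc(O[Si](C)(C)C(C)(C)C)cc1)C[C@H](O[Si](C)(C)C(C)(C)C)C=Cc1ccc(O[Si](C)(C)C(C)(C)C)cc1
F4 | step 3 | (3R,5R)-5-[(tert-butyldimethylsilyl)oxy]-1,7-bis{4-[(tert-butyldimethylsilyl)oxy]phenyl}heptan-3-yl acetate | CC(=O)O[C@H](CCc1ccc(O[Si](C)(C)C(C)(C)C)cc1)C[C@H](O[Si](C)(C)C(C)(C)C)CCc1ccc(O[Si](C)(C)C(C)(C)C)cc1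
F0 | step 4 | none | none
F5 | step 5 | (3R,5R)-1,7-bis(4-hydroxyphenyl)heptane-3,5-diol | O[C@H](CCc1ccc(O)cc1)C[C@H](O)CCc1ccc(O)cc1
F6 | step 5 | (4R,6R)-2-methoxy-2-methyl-4,6-bis[2-(4-hydroxyphenyl)ethyl]-1,3-dioxane | COC1(C)O[C@H](CCc2ccc(O)cc2)C[C@@H](CCc2ccc(O)cc2)O1
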